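(The numbers in the tables are calculated for substances that don't exist; the scatter is artificial.)

The target in the ash run came late, so I followed one reacted molecule and asked its chance of standing as target.

- ash: starting material 0.85 M; reagent in the second phase 1.2 equiv; run made earlier
- flask: starting material 1.7 M; reagent in the second phase 1.20 equiv; time 4.0 h; volume of the second phase over the first 1.0

ash run (percent of the starting material charged)

| time / h | target / % | starting material / % |
|---|---|---|
| 0.250 | 0.3 | 98.8 |
| 0.667 | 1.6 | 93.0 |
| 1.33 | 4.5 | 84.3 |
| 3.00 | 15.1 | 65.7 |

(readings scatter by 0.5 percentage points)

1. how much target there is at 4.0 h, in percent of the starting material charged
2. part of the starting material charged that has reacted at 4.0 h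

- in the second phase: reagent in the second phase; everything else is in the first
- charges count per volume of the first phase; a concentration in a rate is the amount of a species over the volume of its own phase; every rate counts per litre of the first phase
- the earlier runs hold the two phases in the same ratio of volumes as the flask asked about
- what has gone from starting material into another species counts as reacted, even if it can come back

That chance is the target share, the selectivity: target over starting material reacted, 0.440 as read at 3.00 h. But it had read 0.287 at 1.33 h, so it was lower earlier and still climbing. The flask runs longer, at twice the concentration, so I took the last reading as my low estimate of the flask's share, an estimate and no bound, with the scatter of the readings on it.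

The forecast gave 28% and 50%, reading “largely transfer-limited consumption”. Its pair means a share of 0.560, above my low estimate, and on its conversion my estimate gave 22.0% of target, below its number.

The flask gave 28.9% and 54.4%.

    reagent in the reaction phase ⇌ reagent in the second phase, rate k1*([reagent in the reaction phase] - [reagent in the second phase]/K1) per volume of the first phase (partition coefficient = 0.550, kL = 0.190 h⁻¹)
    starting material + reagent in the reaction phase → target (k = 0.250 L mol⁻¹ h⁻¹)
    reagent in the reaction phase + target → over-reacted product (k = 0.150 L mol⁻¹ h⁻¹)
    starting material ⇌ dormant form (K = 0.840, k = 0.0890 h⁻¹)

The flask's share was 0.532, above my low estimate, and the reacted remainder stood as dormant form 20.1% and over-reacted product 5.35%. A neighbour flask charged with 1.0 M, read at the same time, had 46.6% reacted, so my low estimate gave it 20.5% of target. It held 22.4%, a share of 0.481, lower than the flask's, with its dormant form at 21.5%.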